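**Analysis of the target**

Brandisianin A (10) is an isoflavone: ring A is fused to the γ-pyranone ring C, and ring B sits on C3 through the C3–C1' bond. There are no stereocenters, so the task is one of connectivity and oxygen pattern only. Ring A carries free hydroxyls at C5 (hydrogen-bonded to the C4 carbonyl) and C7. Ring B is a 1,2,4-trioxygenated benzene with methyl ethers at C2' and C5' and a 3-methylbut-2-enyl (prenyl) ether at C4'. The prenyl ether is the sensitive group: it does not survive strong Brønsted or Lewis acids, hydrogenation or prolonged heating, and the pyranone is opened by hard nucleophiles at C2. The difficulty is to join C3 to C1' next to the 2'-methoxy group while one of three ring B oxygens is differentiated and both ring A phenols end up free; the usual answers (a halogenated or metalated ring B, or a deoxybenzoin) cost steps. The feature used here is that in 1,4-dimethoxy-2-prenyloxybenzene (7) the only unhindered CH activated by two oxygens, para to the prenyloxy group and ortho to a methoxy group, is the carbon that becomes C1'. The bare arene can therefore be joined to C3 by C–H functionalisation, and ring C can be closed through O1–C2 in the same operation.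

**Retrosynthetic reasoning**

10 to 9. The two phenols at C5 and C7 are traced back to the pivalate esters of 9. Ring A must enter the oxidative step with its oxygens masked, and the mask must come off without acid (prenyl ether), without hydrogen (prenyl alkene) and without prolonged exposure to a hard nucleophile (C2 of the pyranone). Hindered aryl esters meet these demands, since alkoxide cleaves them at or below room temperature. Unlike alkyl or acetal ethers they also withdraw electron density from ring A, which the preceding step needs.

9 to 4 and 7. In 9 the bonds C3–C1' and O1–C2 are cut together. Ring B becomes the unfunctionalised arene 7. Ring A with its three-carbon chain becomes the ortho-hydroxyaryl enaminone 4, whose α-carbon is C3 and whose amino-bearing carbon is C2. Other cuts (C2–C3 of a deoxybenzoin, or C3–C1' between a halide and a boron reagent) all need a ring B already substituted at C1'. Here the innate reactivity of that carbon does the work, and two skeletal bonds and one ring are gained in a single convergent step. The forward reaction must remove two electrons and two protons from the pair, join the enaminone α-carbon to one particular CH of 7, avoid arene–arene coupling, and then let the chelated phenolic oxygen displace the amine. The open-chain α-aryl enaminone 8 is the expected link between the two events.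

4 to 2 and 3. The bond between the α- and β-carbons of the enaminone (C3–C2 of the later chromone) is cut to give methyl ketone 2 and amide acetal 3, which supplies C2 and the amine leaving group. This is the standard entry to such enaminones. The forward condensation must leave the chelated hydroxyl unalkylated and both esters intact.

2 to 1. The two ester C–O bonds are cut to give 1. The forward acylation must stop after the 4-hydroxyl and one of the two equivalent ortho hydroxyls. The hydroxyl that remains is the one hydrogen-bonded to the ketone, and it is the one that later closes ring C.

7 to 5 and 6. The O–CH2 bond of the prenyl ether is cut to give phenol 5 and allylic bromide 6. Placing the prenyl group on the only hydroxyl of a commercial phenol settles from the start which ring B oxygen carries it. The price is that the ether must survive the anodic step.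

**Alternatives that were turned down**

Alternative 1: Ring C is cut at C3–C4 and O1–C8a. Ring B enters as the enamine A1 of its arylacetaldehyde and ring A as 2,4,6-trifluorobenzoyl chloride A2. C-acylation of A1 by A2, exchange of nitrogen for oxygen with aqueous base, and displacement of an ortho fluoride by the enolate oxygen would give the 5,7-difluoroisoflavone A3.
- For it: every event is a classical polar reaction (enamine acylation, SNAr on a fluoroarene activated by an ortho carbonyl) with unambiguous regiochemistry, and ring A needs no protecting group on the way in. On the reliability of the central step it is stronger than the chosen route.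
- Against it: A3 carries fluorine where 10 carries hydroxyl. Two further C–F to C–O exchanges are needed, with an oxygen nucleophile that can also add to C2 and open the pyranone, and the oxygen surrogate must then be unmasked without acid or hydrogen. A1 also presupposes an arylacetaldehyde, so ring B has to be formylated at C1' and homologated in separate steps.
- Comparison: the count is roughly twice that of the chosen route. The chosen route gives up certainty in the key step, but uses ring B as the bare arene and ends one mild methanolysis away from the target.

Alternative 2: Ring B is built, not brought in. The disconnection is C1'–C2' of a ring B quinone. Thermolysis of the racemic 4-alkynyl-4-hydroxycyclobutenone A4 opens the four-membered ring, and re-closure between the ketene carbon and the distal alkyne carbon would give the 2-benzyloxy-5-(chromon-3-yl)benzoquinone A5.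
- For it: the three ring B oxygens are differentiated by construction (two quinone carbonyls for the methoxy groups, benzyloxy at the future prenyloxy position). No arene site selectivity is needed, and on this point it is stronger than the chosen route, which relies on the innate selectivity of 7.
- Against it: an alkyne substituent that stabilises an adjacent radical, as the conjugated chromon-3-yl group does, favours the competing five-ring closure onto the proximal alkyne carbon. A4 must be made from a metal acetylide that carries an electrophilic chromone in the same molecule. After A5 five operations remain (quinone reduction, double O-methylation, debenzylation, prenylation, desilylation), against one after 9.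
- Comparison: the chosen route is far shorter and carries the prenyl ether from its first step.

Alternative 3: Ring C is cut at O1–C8a and C4–C4a, so ring A comes from an aryne. The enolate of the α-formyl arylacetate A6 meets the aryne released by fluoride from silyl triflate A7. O-attack at the aryne carbon remote from the flanking alkoxy group, then acylation of the aryl anion by the ester, would give the bis-MOM isoflavone A8.
- For it: both bonds from ring C to ring A form in one nearly neutral step, the flanking alkoxy group directs the nucleophile to the right aryne carbon, and the closure mirrors the known aryne route from salicylates to xanthones. In certainty about the ring B pattern it equals Alternative 1 and exceeds the chosen route.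
- Against it: enolates of 1,3-dicarbonyl compounds usually attack arynes through carbon and insert the aryne into the C–C bond, which competes with the required O-arylation. A prenyl alkene would undergo an ene reaction with the aryne, so A8 carries an allyl ether that must later be converted by cross-metathesis. The MOM groups need acid, which has to be applied before the prenyl group exists. A6 and A7 each take several steps, and A6 again needs a ring B functionalised at C1'.
- Comparison: it is at least twice as long and has two uncertain steps where the chosen route has one.

Key step: step 4

Remark: 2,5-dimethoxyphenol (5) is taken as a commercial compound; the transient enaminone 8 is expected as a mixture of C=C isomers whose geometry is erased on ring closure, so no geometric descriptor is given for it.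

**Route**

Step 1
Reactants: 1 2',4',6'-trihydroxyacetophenone
Product: 2 2'-hydroxy-4',6'-bis(pivaloyloxy)acetophenone
Conditions: PivCl (2.1 equiv), Et3N (2.3 equiv), THF, 0 °C
Reagents that add atoms: pivaloyl chloride, CC(C)(C)C(=O)Cl
Why: Selective O-acylation of phenols: the 4-hydroxyl and one of the two equivalent ortho hydroxyls should react, while the last hydroxyl is held in a hydrogen bond to the ketone and flanked by the acetyl group. The bulk of the pivaloyl group sharpens this difference, which is the same one that underlies the usual bis-protections of this ketone.

Step 2
Reactants: 2 2'-hydroxy-4',6'-bis(pivaloyloxy)acetophenone, 3 N,N-dimethylformamide dimethyl acetal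
Product: 4 (E)-3-(dimethylamino)-1-[2-hydroxy-4,6-bis(pivaloyloxy)phenyl]prop-2-en-1-one
Conditions: 3 (1.5 equiv), toluene, 70 °C, slow N2 stream to carry off MeOH
Reagents that add atoms: none
Why: Enaminone formation by condensation of a methyl ketone with an amide acetal; the push-pull alkene should settle in the (E) form, and the chelated hydroxyl stays free as in other ortho-hydroxyacetophenones. The hindered pivalates are chosen because they resist traces of methoxide far better than acetates, and the moderate temperature with removal of methanol protects them further.

Step 3
Reactants: 5 2,5-dimethoxyphenol, 6 1-bromo-3-methylbut-2-ene (prenyl bromide)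
Product: 7 1,4-dimethoxy-2-(3-methylbut-2-enyloxy)benzene
Conditions: K2CO3, acetone, reflux
Reagents that add atoms: none
Why: Williamson ether synthesis: the phenoxide displaces the primary allylic bromide by SN2, and in a polar aprotic medium with carbonate O-alkylation should prevail over C-alkylation.

Step 4
Reactants: 4 (E)-3-(dimethylamino)-1-[2-hydroxy-4,6-bis(pivaloyloxy)phenyl]prop-2-en-1-one, 7 1,4-dimethoxy-2-(3-methylbut-2-enyloxy)benzene
Product: 9 3-[2,5-dimethoxy-4-(3-methylbut-2-enyloxy)phenyl]-5,7-bis(pivaloyloxy)chromen-4-one, via α-aryl enaminone 8 (not isolated)
Conditions: 7 (1 equiv), 4 (1.5 equiv); graphite anode, Pt cathode, undivided cell, constant current (ca. 2.2 F per mol of 7), nBu4NBF4, MeCN/(CF3)2CHOH (4:1), rt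
Reagents that add atoms: none
Why: Proposed new method: arene 7 is expected to be the most easily oxidised component, and its radical cation, kept alive by the fluorinated alcohol, is attacked by the nucleophilic α-carbon of 4 at the CH para to the prenyloxy group; loss of a second electron and of the ring proton restores ring B with the new C3–C1' bond, and loss of the α-proton from the resulting iminium ion gives 8 (if 4 is oxidised first, its α-radical iminium ion adds to the same arene carbon and the paths converge). The chelated 2-hydroxyl of 8 then adds to the amino-bearing carbon and dimethylamine is expelled, forming O1–C2 and ring C; counted on the vinylogous amide this is a 6-endo-trig addition–elimination, and counted on the C-protonated iminium form a 6-exo-trig addition, both allowed. No stereocenter is formed. The closest known reaction types are the anodic dehydrogenative cross-coupling of electron-rich arenes through their radical cations in (CF3)2CHOH, the oxidative C3-functionalisation–annulation cascades of ortho-hydroxyaryl enaminones, and the closure of α-aryl ortho-hydroxyaryl enaminones that ends the deoxybenzoin route to isoflavones; what has not been shown is an unfunctionalised arene as the partner of the enaminone. Site selectivity on 7 is required: the reacting carbon is activated by a para and an ortho oxygen and is unhindered, the other doubly activated CH is wedged between two alkoxy groups, and the third CH has only one ortho oxygen. Chemoselectivity is required against oxidation of ring A, of the alkene and of the product: the ketone and the two pivalates raise the potential of ring A, an isolated trisubstituted alkene is oxidised well above a trialkoxybenzene, and the chromonyl group makes ring B of 9 poorer than 7. The cathode reduces protons to H2, and the liberated amine is held as its ammonium salt by the acidic alcohol, which keeps it away from the anode and from the esters.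

Step 5
Reactants: 9 3-[2,5-dimethoxy-4-(3-methylbut-2-enyloxy)phenyl]-5,7-bis(pivaloyloxy)chromen-4-one
Product: 10 brandisianin A, 3-[2,5-dimethoxy-4-(3-methylbut-2-enyloxy)phenyl]-5,7-dihydroxychromen-4-one
Conditions: NaOMe (2.5 equiv), MeOH/THF, 0 °C to rt; then AcOH
Reagents that add atoms: none
Why: Base-mediated transesterification (methanolysis) of aryl esters: both pivalates are activated because their phenoxide leaving groups are conjugated with the C4 carbonyl. The phenoxides formed make C2 less electrophilic, so ring C should stay closed, and the acid-free conditions leave the prenyl ether alone.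

**Compound list**

1 | 2',4',6'-trihydroxyacetophenone | CC(=O)c1c(O)cc(O)cc1O | starting material
2 | 2'-hydroxy-4',6'-bis(pivaloyloxy)acetophenone | CC(=O)c1c(O)cc(OC(=O)C(C)(C)C)cc1OC(=O)C(C)(C)C | intermediate
3 | N,N-dimethylformamide dimethyl acetal | COC(OC)N(C)C | starting material
4 | (E)-3-(dimethylamino)-1-[2-hydroxy-4,6-bis(pivaloyloxy)phenyl]prop-2-en-1-one | CN(C)/C=C/C(=O)c1c(O)cc(OC(=O)C(C)(C)C)cc1OC(=O)C(C)(C)C | intermediate
5 | 2,5-dimethoxyphenol | COc1ccc(OC)c(O)c1 | starting material
6 | 1-bromo-3-methylbut-2-ene (prenyl bromide) | CC(C)=CCBr | starting material
7 | 1,4-dimethoxy-2-(3-methylbut-2-enyloxy)benzene | COc1ccc(OC)c(OCC=C(C)C)c1 | intermediate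
8 | 2-[2,5-dimethoxy-4-(3-methylbut-2-enyloxy)phenyl]-3-(dimethylamino)-1-[2-hydroxy-4,6-bis(pivaloyloxy)phenyl]prop-2-en-1-one (C=C geometry not fixed) | CN(C)C=C(c1cc(OC)c(OCC=C(C)C)cc1OC)C(=O)c1c(O)cc(OC(=O)C(C)(C)C)cc1OC(=O)C(C)(C)C | intermediate (not isolated)
9 | 3-[2,5-dimethoxy-4-(3-methylbut-2-enyloxy)phenyl]-5,7-bis(pivaloyloxy)chromen-4-one | COc1cc(-c2coc3cc(OC(=O)C(C)(C)C)cc(OC(=O)C(C)(C)C)c3c2=O)c(OC)cc1OCC=C(C)C | intermediate
10 | brandisianin A | COc1cc(-c2coc3cc(O)cc(O)c3c2=O)c(OC)cc1OCC=C(C)C | target

**Step count and least certain steps**

Total step count: 5. Longest linear sequence: 4 steps (1 → 2 → 4 → 9 → 10; steps 1, 2, 4 and 5).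

Step 4 (key step, new method).
- Most likely failure: loss of cross-selectivity at the anode. The radical cation of 7 may be captured by a second molecule of 7 (dehydrodimerisation) instead of by 4, because trialkoxybenzenes dimerise readily under such conditions and the α-carbon of 4 is dulled by hydrogen bonding to the fluorinated alcohol.
- Related drains: closure of 4 to the C3-unsubstituted chromone in the weakly acidic medium before any coupling, and fragmentation of the radical cation with loss of the prenyl group as an allyl cation.
- Fallback (known chemistry), setting out from 4 and 5 and returning at 9: the C3–C1' bond is made by cross-coupling of prefunctionalised partners. Iodine (I2, CHCl3, rt) iodinates the α-carbon of 4 and the same ring closure follows, giving 3-iodo-5,7-bis(pivaloyloxy)chromen-4-one F1. Phenol 5 is brominated para to the hydroxyl (NBS, MeCN, 0 °C) to 4-bromo-2,5-dimethoxyphenol F2, which is alkylated with 6 (K2CO3, acetone) to 1-bromo-2,5-dimethoxy-4-(3-methylbut-2-enyloxy)benzene F3. Miyaura borylation (B2pin2, PdCl2(dppf), KOAc, dioxane, 80 °C) converts F3 into 2-[2,5-dimethoxy-4-(3-methylbut-2-enyloxy)phenyl]-4,4,5,5-tetramethyl-1,3,2-dioxaborolane F4. Suzuki–Miyaura coupling of F1 with F4 (Pd(PPh3)4, K3PO4, dioxane/H2O, 70 °C) should give 9; any pivalate lost in the basic medium is of no consequence, since step 5 removes both.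

Step 2.
- Most likely failure: loss of a pivalate during the condensation. The acetal is in equilibrium with an iminium methoxide pair, and methoxide can transesterify the activated aryl ester para to the ketone; the freed phenoxide would then be O-methylated by the reagent. Transfer of the ortho acyl group to the ketone enolate (Baker–Venkataraman type) is a second possibility.
- Fallback, setting out from 1 and returning at 4: the esters are installed only after the enaminone exists. Benzylation of 1 (BnBr, K2CO3, DMF) gives 1-[2,4-bis(benzyloxy)-6-hydroxyphenyl]ethanone F5, which condenses with 3 (toluene, 90 °C) to (E)-1-[2,4-bis(benzyloxy)-6-hydroxyphenyl]-3-(dimethylamino)prop-2-en-1-one F6. Hydrogenolysis (H2, Pd/C, EtOAc), which the vinylogous amide should withstand, gives (E)-3-(dimethylamino)-1-(2,4,6-trihydroxyphenyl)prop-2-en-1-one F7. Pivalic anhydride (Et3N, cat. DMAP, THF, 0 °C) then acylates the two hydroxyls that are not locked to the strongly accepting enaminone carbonyl, giving 4.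

Step 1.
- Most likely failure: incomplete discrimination between the second ortho hydroxyl and the chelated one, so that mono-, bis- and tris-esters form together.
- Fallback, setting out from 1 and returning at 2: the chelated hydroxyl is masked together with the ketone. BF3·OEt2 (EtOAc, rt) converts 1 into its difluoroboron chelate, 2,2-difluoro-5,7-dihydroxy-4-methyl-1,3,2-benzodioxaborinine F8, in which the ketone oxygen and one ortho oxygen are bound to boron. The two remaining hydroxyls are acylated exhaustively (PivCl, pyridine, CH2Cl2) to the bis-pivalate chelate, 2,2-difluoro-4-methyl-5,7-bis(pivaloyloxy)-1,3,2-benzodioxaborinine F9. Mild hydrolysis of the chelate (aq. NaOAc, THF/MeOH, rt) releases 2.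

**Further compounds**

F1 | step 4 | 3-iodo-5,7-bis(pivaloyloxy)chromen-4-one | CC(C)(C)C(=O)Oc1cc(OC(=O)C(C)(C)C)c2c(c1)occ(I)c2=O
F2 | step 4 | 4-bromo-2,5-dimethoxyphenol | COc1cc(Br)c(OC)cc1O
F3 | step 4 | 1-bromo-2,5-dimethoxy-4-(3-methylbut-2-enyloxy)benzene | COc1cc(Br)c(OC)cc1OCC=C(C)C
F4 | step 4 | 2-[2,5-dimethoxy-4-(3-methylbut-2-enyloxy)phenyl]-4,4,5,5-tetramethyl-1,3,2-dioxaborolane | COc1cc(B2OC(C)(C)C(C)(C)O2)c(OC)cc1OCC=C(C)C
F5 | step 2 | 1-[2,4-bis(benzyloxy)-6-hydroxyphenyl]ethanone | CC(=O)c1c(O)cc(OCc2ccccc2)cc1OCc1ccccc1
F6 | step 2 | (E)-1-[2,4-bis(benzyloxy)-6-hydroxyphenyl]-3-(dimethylamino)prop-2-en-1-one | CN(C)/C=C/C(=O)c1c(O)cc(OCc2ccccc2)cc1OCc1ccccc1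
F7 | step 2 | (E)-3-(dimethylamino)-1-(2,4,6-trihydroxyphenyl)prop-2-en-1-one | CN(C)/C=C/C(=O)c1c(O)cc(O)cc1O
F8 | step 1 | 2,2-difluoro-5,7-dihydroxy-4-methyl-1,3,2-benzodioxaborinine (difluoroboron chelate of 1) | CC1=[O+][B-](F)(F)Oc2cc(O)cc(O)c12
F9 | step 1 | 2,2-difluoro-4-methyl-5,7-bis(pivaloyloxy)-1,3,2-benzodioxaborinine (difluoroboron chelate of 2) | CC1=[O+][B-](F)(F)Oc2cc(OC(=O)C(C)(C)C)cc(OC(=O)C(C)(C)C)c12
A1 | alternative 1 | 4-[(E)-2-[2,5-dimethoxy-4-(3-methylbut-2-enyloxy)phenyl]ethenyl]morpholine | COc1cc(/C=C/N2CCOCC2)c(OC)cc1OCC=C(C)C
A2 | alternative 1 | 2,4,6-trifluorobenzoyl chloride | O=C(Cl)c1c(F)cc(F)cc1F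
A3 | alternative 1 | 3-[2,5-dimethoxy-4-(3-methylbut-2-enyloxy)phenyl]-5,7-difluorochromen-4-one | COc1cc(-c2coc3cc(F)cc(F)c3c2=O)c(OC)cc1OCC=C(C)C
A4 | alternative 2 | 3-(benzyloxy)-4-hydroxy-4-{[4-oxo-5,7-bis(triisopropylsilyloxy)chromen-3-yl]ethynyl}cyclobut-2-en-1-one (racemic) | O=C1C=C(OCc2ccccc2)C1(O)C#Cc1coc2cc(O[Si](C(C)C)(C(C)C)C(C)C)cc(O[Si](C(C)C)(C(C)C)C(C)C)c2c1=O
A5 | alternative 2 | 2-(benzyloxy)-5-[4-oxo-5,7-bis(triisopropylsilyloxy)chromen-3-yl]cyclohexa-2,5-diene-1,4-dione | O=C1C=C(OCc2ccccc2)C(=O)C=C1c1coc2cc(O[Si](C(C)C)(C(C)C)C(C)C)cc(O[Si](C(C)C)(C(C)C)C(C)C)c2c1=O
A6 | alternative 3 | methyl 2-[4-(allyloxy)-2,5-dimethoxyphenyl]-3-oxopropanoate (aldehyde tautomer drawn; racemic and enolisable) | COC(=O)C(C=O)c1cc(OC)c(OCC=C)cc1OC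
A7 | alternative 3 | 3,5-bis(methoxymethoxy)-2-(trimethylsilyl)phenyl trifluoromethanesulfonate | COCOc1cc(OCOC)c([Si](C)(C)C)c(OS(=O)(=O)C(F)(F)F)c1
A8 | alternative 3 | 3-[4-(allyloxy)-2,5-dimethoxyphenyl]-5,7-bis(methoxymethoxy)chromen-4-one | C=CCOc1cc(OC)c(-c2coc3cc(OCOC)cc(OCOC)c3c2=O)cc1OC
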